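**Plan**

- Retrosynthesis: ring A is opened at C1=C2 (aldol condensation of a C1 aldehyde on C10 with C2 of a C3 ketone). Further cuts are C2–C3 (alkoxymethyl anion + enal), C13=C14 (olefination), C5–C19 and C9–C20 (conjugate methylations), C9–C11 (1,2-addition, then 1,3-shift of oxygen from C9 to C7) and C10–C1 (enolate hydroxymethylation). This leads back to (R)-carvone.
- Forward: the carvone ring becomes ring B (C5–C10) and its isopropenyl group becomes C4=C18 and C3. The side chain is finished on the monocycle, and ring A (C1–C5, C10) is closed in the last step but one.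
- Enabling feature: in the ring-A precursor the C3 ketone lies between the sp2 carbon C4 (C4=C18) and the oxygenated CH2 C2, so C2 is its only enolisable position. C2 is 1,5-related to the C1 aldehyde, which sits cis to C4 on ring B. One condensation therefore gives the C1=C2 bond, the C2 enol oxygen next to the C3 ketone and the C4 methylene, and the cis-decalin.
- Stereochemistry: C5 of (R)-carvone directs C10 (anti aldol), then C9 and C8 (cuprate trans to the isopropenyl group, protonation). C5 is then erased by dehydrogenation and rebuilt as a quaternary centre (methyl anti to the C10 substituent). C7 comes from a thermodynamic reduction and 13E from the olefination.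

Key step: step 15

Remark: clerodane numbering is used for all intermediates (carvone C1, C2, C3, C4, C5, C6 = C9, C8, C7, C6, C5, C10); "up" is the ring-B face that carries H-10, CH3-19, C-11 and the C-7 oxygen in the target, "down" the face of C-1, C-4, CH3-20 and CH3-17.

**Route**

Step 1
Reactants: 1 (R)-(−)-carvone
Product: 3 trans-6-[(tert-butyldimethylsilyloxy)methyl]carvone (CH2OSi down on C10; isopropenyl up on C5), via hydroxymethyl ketone 2 (not isolated)
Conditions: LiN(i-Pr)2, THF, −78 °C; CH2O (gas, from cracked paraformaldehyde), −78 °C; H2O; crude 2: t-BuMe2SiCl, imidazole, DMF, 0 °C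
Reagents that add atoms: formaldehyde, C=O; tert-butyldimethylsilyl chloride, CC(C)(C)[Si](C)(C)Cl
Why: Kinetic α'-deprotonation gives the cross-conjugated lithium enolate, whose aldol addition to formaldehyde should occur on the face opposite the neighbouring C5 isopropenyl group (C10 set trans, also the thermodynamic isomer), and silylation of the crude primary alcohol prevents retro-aldol cleavage or dehydration.

Step 2
Reactants: 3 trans-6-[(tert-butyldimethylsilyloxy)methyl]carvone
Product: 4 tertiary allylic alcohol carrying the but-3-enyl group on C9 (both C9 epimers)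
Conditions: but-3-enylmagnesium bromide, CeCl3, THF, −78 → 0 °C; H2O
Reagents that add atoms: but-3-enylmagnesium bromide, C=CCC[Mg]Br
Why: Organocerium-type 1,2-addition to the hindered, enolisable enone carbonyl should suppress enolisation and conjugate addition; the configuration of the new carbinol centre does not matter because step 3 removes it.

Step 3
Reactants: 4 tertiary allylic alcohol
Product: 5 3-(but-3-enyl)-2-methyl-5-isopropenyl-4-[(tert-butyldimethylsilyloxy)methyl]cyclohex-2-en-1-one (C7 ketone, C8=C9, substituents on C10 and C5 trans)
Conditions: pyridinium chlorochromate (C5H5NH)[CrO3Cl] (2 equiv), CH2Cl2, rt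
Reagents that add atoms: pyridinium chlorochromate, [O-][Cr](=O)(=O)Cl.c1cc[nH+]cc1
Why: Babler–Dauben oxidative transposition: the tertiary chromate ester undergoes a 1,3-shift to C7 and is oxidised there, which moves the oxygen from C9 to C7 and makes C9 the β-carbon of the enone; no stereocentre is formed.

Step 4
Reactants: 5 transposed enone
Product: 7 C7 ketone with quaternary C9 (CH3-20 down; but-3-enyl up) and CH3-17 down, via silyl enol ether 6 (not isolated)
Conditions: Me2CuLi (from MeLi and CuI), Me3SiCl, Et2O/THF, −78 → −20 °C; then K2CO3 (cat.), MeOH, 0 °C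
Reagents that add atoms: lithium dimethylcuprate, [Li+].C[Cu-]C
Why: Chlorosilane-accelerated Gilman conjugate addition: axial attack on the half-chair that keeps the trans C10 and C5 substituents pseudoequatorial should deliver CH3-20 to the down face, trans to the C5 isopropenyl group as in cuprate additions to carvone (the other face would meet the isopropenyl group syn-axially), and methanolysis of 6 protonates C8 anti to the new pseudoaxial methyl to give CH3-17 down, which is also the all-equatorial thermodynamic epimer.

Step 5
Reactants: 7 C7 ketone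
Product: 9 C5=C6 enone bearing the isopropenyl group on C5 (dienone), via silyl enol ether 8 (not isolated)
Conditions: LiN(i-Pr)2, Me3SiCl, THF, −78 °C; then Pd(OAc)2 (1.1 equiv), MeCN, rt
Reagents that add atoms: none
Why: Saegusa–Ito dehydrogenation: kinetic deprotonation should take place at the C6 methylene and not at the hindered C8 methine, so CH3-17 is untouched, and the original carvone stereocentre C5 is erased so that it can be rebuilt as a quaternary centre.

Step 6
Reactants: 9 dienone
Product: 10 C7 ketone with quaternary C5 (CH3-19 up; isopropenyl down)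
Conditions: MeMgBr (1.5 equiv), Cu(OTf)2 (5 mol %), 1,3-dimesitylimidazolium chloride (6 mol %), Et2O, −30 → 0 °C; H2O
Reagents that add atoms: methylmagnesium bromide, C[Mg]Br
Why: Copper–N-heterocyclic-carbene-catalysed conjugate addition of a Grignard reagent to a 3-alkenylcyclohex-2-enone, a combination known to favour 1,4- over 1,6-addition and to build quaternary centres; A(1,2) strain with the C5 isopropenyl group holds the C10 CH2OSi group pseudoaxial on the down face, so methyl should enter C5 from the up face and the isopropenyl group (C4) should end cis to C1.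

Step 7
Reactants: 10 C7 ketone
Product: 11 C7 alcohol (hydroxyl up, equatorial)
Conditions: Li, NH3 (l), THF, EtOH, −78 °C; then H2O
Reagents that add atoms: none
Why: Dissolving-metal reduction passes through the ketyl and the carbinyl anion and should give the more stable equatorial alcohol (oxygen up, trans to CH3-17) in the chair that keeps C-1, C-11, CH3-17 and CH3-19 equatorial, whereas a kinetic hydride would be pushed to the up face by the syn-axial CH3-20 and C-4 and would give the axial epimer; the isolated alkenes and the silyl ether are inert.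

Step 8
Reactants: 11 C7 alcohol
Product: 12 C7 acetate
Conditions: Ac2O, pyridine, 4-(dimethylamino)pyridine (cat.), CH2Cl2, rt
Reagents that add atoms: acetic anhydride, CC(=O)OC(C)=O
Why: Nucleophile-catalysed acylation of the equatorial secondary alcohol; no stereocentre is affected.

Step 9
Reactants: 12 C7 acetate
Product: 13 methyl ketone (3-oxobutyl group on C9)
Conditions: PdCl2 (10 mol %), CuCl, O2 (1 atm), DMF/H2O 7:1, rt
Reagents that add atoms: water, O
Why: Tsuji–Wacker oxidation is selective for the monosubstituted terminal alkene (Markovnikov, C13 ketone), while the 1,1-disubstituted isopropenyl group on the quaternary C5 should not react.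

Step 10
Reactants: 13 methyl ketone
Product: 14 tert-butyl (13E)-enoate
Conditions: (EtO)2P(O)CH2CO2t-Bu, NaH, THF, 0 → 50 °C
Reagents that add atoms: tert-butyl diethylphosphonoacetate, CCOP(=O)(OCC)CC(=O)OC(C)(C)C
Why: Horner–Wadsworth–Emmons olefination of the methyl ketone should give mainly the E enoate (C-12 trans to the ester), with any Z isomer removed by chromatography; the tert-butyl ester is chosen so that the acid can later be freed without touching the acetate.

Step 11
Reactants: 14 tert-butyl (13E)-enoate
Product: 16 enal (C3 aldehyde on C4=C18), via allylic alcohol 15 (not isolated)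
Conditions: SeO2 (0.3 equiv), t-BuOOH, CH2Cl2, rt; then MnO2, CH2Cl2, rt
Reagents that add atoms: tert-butyl hydroperoxide, CC(C)(C)OO (its oxygen is relayed by selenium dioxide, O=[Se]=O)
Why: Riley-type allylic oxidation (ene reaction, then 2,3-shift) can only use the C3 methyl of the electron-rich 1,1-disubstituted alkene because C5 carries no hydrogen, the electron-poor enoate alkene should react far more slowly, and MnO2 takes the primary allylic alcohol on to the enal.

Step 12
Reactants: 16 enal
Product: 17 C3 carbinol carrying C2 as CH2OCH2OCH3 (both C3 epimers)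
Conditions: Bu3SnCH2OCH2OMe, n-BuLi, THF, −78 °C; then 16, −78 °C; H2O
Reagents that add atoms: tributyl[(methoxymethoxy)methyl]stannane, CCCC[Sn](CCCC)(CCCC)COCOC
Why: Tin–lithium exchange gives the α-alkoxymethyllithium, which should add 1,2 to the enal much faster than to the acetate or the tert-butyl ester at −78 °C; the new C3 carbinol configuration is removed in step 14.

Step 13
Reactants: 17 C3 carbinol
Product: 18 diol (C1 and C3 hydroxyls)
Conditions: HF·pyridine, pyridine, THF, 0 °C → rt
Reagents that add atoms: none
Why: Fluoride-mediated cleavage of the primary silyl ether under buffered conditions that leave the methoxymethyl ether, the acetate and the tert-butyl ester intact.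

Step 14
Reactants: 18 diol
Product: 19 keto aldehyde (C1 aldehyde on C10; C3 ketone flanked by C4=C18 and CH2OCH2OCH3)
Conditions: Dess–Martin periodinane (3 equiv), CH2Cl2, 0 °C → rt
Reagents that add atoms: none
Why: Dess–Martin oxidation takes the allylic secondary and the hindered primary alcohol to ketone and aldehyde in one operation under neutral conditions, so the C10 stereocentre next to the aldehyde is not exposed to base.

Step 15
Reactants: 19 keto aldehyde
Product: 21 2-O-methoxymethyl tert-butyl ester of the target, via aldol 20 (not isolated)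
Conditions: 1,8-diazabicyclo[5.4.0]undec-7-ene (1.5 equiv), MeCN, 0 → 40 °C
Reagents that add atoms: none
Why: Intramolecular aldol condensation of a 1,5-keto aldehyde: the amidine forms the enolate of the C3 ketone, which can only form toward C2 because C4 is the sp2 carbon of the exocyclic methylene, the enolate adds to the C1 aldehyde, and E1cB loss of water from 20 gives the C1=C2 enol ether conjugated to C3=O. The closest known reaction type is the base-mediated aldol cyclodehydration of α-alkoxy ketones with aldehydes to 2-alkoxy enones (protected diosphenols). Ring A (C1–C2–C3–C4–C5–C10) closes in the 6-(enolendo)-exo-trig mode from an equatorial C1 on C10 and an axial C4 on C5, which is the cis ring fusion. No new stereocentre survives, since C1 and C2 become sp2; C10 keeps its configuration, and if its α-formyl hydrogen exchanges, only the epimer with C1 cis to C4 can reach a chair transition state, because the trans-fused alternative would force CH3-17, C-11, CH3-19 and the C7 acetoxy group axial, so the closure is stereoconvergent toward the cis-decalin. The selectivity needed is chemoselectivity: the C1 aldehyde is the only electrophile within reach of a six-membered transition state, the acetate and tert-butyl ester are not attacked by the non-nucleophilic amidine, and the exposed C18 terminus of the enone is spared because no alkoxide or amine nucleophile is present. One operation thus delivers the full oxidation pattern of ring A (C2 enol oxygen, C3 ketone, C4=C18) together with the bicyclic skeleton.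

Step 16
Reactants: 21 2-O-methoxymethyl tert-butyl ester of the target
Product: 22 CNP0192653.1
Conditions: CF3CO2H/CH2Cl2 1:4, trace H2O, 0 °C → rt
Reagents that add atoms: none
Why: Acidolysis removes the methoxymethyl group from the enol oxygen (enol acetal) and the tert-butyl group from the ester in one step; the secondary acetate is stable to acid, and the 2,3-dione can only enolise toward C1 because C4 is sp2, so the diosphenol is the expected tautomer.

**Compound list**

1 | (R)-(−)-carvone | CC1=CC[C@H](CC1=O)C(C)=C | starting material
2 | trans-6-(hydroxymethyl)carvone (CH2OH down on C10, isopropenyl up on C5) | OC[C@@H]1C(=O)C(C)=CC[C@H]1C(C)=C | intermediate (not isolated)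
3 | trans-6-[(tert-butyldimethylsilyloxy)methyl]carvone | CC(C)(C)[Si](C)(C)OC[C@@H]1C(=O)C(C)=CC[C@H]1C(C)=C | intermediate
4 | tertiary allylic alcohol from 3 with but-3-enyl on C9 (both C9 epimers) | CC(C)(C)[Si](C)(C)OC[C@@H]1C(O)(CCC=C)C(C)=CC[C@H]1C(C)=C | intermediate
5 | 3-(but-3-enyl)-2-methyl-5-isopropenyl-4-[(tert-butyldimethylsilyloxy)methyl]cyclohex-2-en-1-one, 4,5-trans (C7 ketone, C8=C9) | CC(C)(C)[Si](C)(C)OC[C@@H]1C(CCC=C)=C(C)C(=O)C[C@H]1C(C)=C | intermediate
6 | C7=C8 trimethylsilyl enol ether with quaternary C9 (CH3-20 down, but-3-enyl up) | CC(C)(C)[Si](C)(C)OC[C@@H]1[C@@](C)(CCC=C)C(C)=C(O[Si](C)(C)C)C[C@H]1C(C)=C | intermediate (not isolated)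
7 | C7 ketone: C9 quaternary (CH3-20 down, but-3-enyl up), CH3-17 down, CH2OSi down on C10, isopropenyl up on C5 | CC(C)(C)[Si](C)(C)OC[C@@H]1[C@@](C)(CCC=C)[C@H](C)C(=O)C[C@H]1C(C)=C | intermediate
8 | C6=C7 trimethylsilyl enol ether of 7 | CC(C)(C)[Si](C)(C)OC[C@@H]1[C@@](C)(CCC=C)[C@H](C)C(O[Si](C)(C)C)=C[C@H]1C(C)=C | intermediate (not isolated)
9 | C5=C6 enone of 7 with the isopropenyl group on sp2 C5 | CC(C)(C)[Si](C)(C)OC[C@@H]1[C@@](C)(CCC=C)[C@H](C)C(=O)C=C1C(C)=C | intermediate
10 | C7 ketone with quaternary C5 (CH3-19 up, isopropenyl down) | CC(C)(C)[Si](C)(C)OC[C@@H]1[C@@](C)(CCC=C)[C@H](C)C(=O)C[C@@]1(C(C)=C)C | intermediate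
11 | C7 alcohol of 10 (hydroxyl up, equatorial) | CC(C)(C)[Si](C)(C)OC[C@@H]1[C@@](C)(CCC=C)[C@H](C)[C@@H](O)C[C@@]1(C(C)=C)C | intermediate
12 | C7 acetate of 11 | CC(C)(C)[Si](C)(C)OC[C@@H]1[C@@](C)(CCC=C)[C@H](C)[C@@H](OC(C)=O)C[C@@]1(C(C)=C)C | intermediate
13 | methyl ketone (3-oxobutyl on C9) | CC(C)(C)[Si](C)(C)OC[C@@H]1[C@@](C)(CCC(C)=O)[C@H](C)[C@@H](OC(C)=O)C[C@@]1(C(C)=C)C | intermediate
14 | tert-butyl (13E)-enoate | CC(C)(C)[Si](C)(C)OC[C@@H]1[C@@](C)(CC/C(C)=C/C(=O)OC(C)(C)C)[C@H](C)[C@@H](OC(C)=O)C[C@@]1(C(C)=C)C | intermediate
15 | primary allylic alcohol (C3 hydroxyl on the C4=C18 unit) | CC(C)(C)[Si](C)(C)OC[C@@H]1[C@@](C)(CC/C(C)=C/C(=O)OC(C)(C)C)[C@H](C)[C@@H](OC(C)=O)C[C@@]1(C(CO)=C)C | intermediate (not isolated)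
16 | enal (C3 aldehyde on C4=C18) | CC(C)(C)[Si](C)(C)OC[C@@H]1[C@@](C)(CC/C(C)=C/C(=O)OC(C)(C)C)[C@H](C)[C@@H](OC(C)=O)C[C@@]1(C(C=O)=C)C | intermediate
17 | C3 carbinol with C2 as CH2OCH2OCH3 (both C3 epimers) | CC(C)(C)[Si](C)(C)OC[C@@H]1[C@@](C)(CC/C(C)=C/C(=O)OC(C)(C)C)[C@H](C)[C@@H](OC(C)=O)C[C@@]1(C(=C)C(O)COCOC)C | intermediate
18 | diol (C1 and C3 hydroxyls) | OC[C@@H]1[C@@](C)(CC/C(C)=C/C(=O)OC(C)(C)C)[C@H](C)[C@@H](OC(C)=O)C[C@@]1(C(=C)C(O)COCOC)C | intermediate
19 | keto aldehyde (C1 aldehyde on C10, C3 ketone) | O=C[C@@H]1[C@@](C)(CC/C(C)=C/C(=O)OC(C)(C)C)[C@H](C)[C@@H](OC(C)=O)C[C@@]1(C(=C)C(=O)COCOC)C | intermediate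
20 | β-hydroxy ketone from C1–C2 aldol addition (C1 and C2 epimers) | C=C1C(=O)C(OCOC)C(O)[C@@H]2[C@@](C)(CC/C(C)=C/C(=O)OC(C)(C)C)[C@H](C)[C@@H](OC(C)=O)C[C@]12C | intermediate (not isolated)
21 | 2-O-methoxymethyl tert-butyl ester of the target | C=C1C(=O)C(OCOC)=C[C@@H]2[C@@](C)(CC/C(C)=C/C(=O)OC(C)(C)C)[C@H](C)[C@@H](OC(C)=O)C[C@]12C | intermediate
22 | CNP0192653.1, (5S,7S,8S,9R,10R)-7-acetoxy-2-hydroxy-3-oxocleroda-1,4(18),13E-trien-15-oic acid (cis-fused) | C=C1C(=O)C(O)=C[C@@H]2[C@@](C)(CC/C(C)=C/C(=O)O)[C@H](C)[C@@H](OC(C)=O)C[C@]12C | target

**Summary**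

Total step count: 16. Longest linear sequence: 16 steps from (R)-carvone (fully linear).

**Steps most likely to fail**

Step 6. The methyl group may be lost to 1,6-addition at the terminal C18 methylene of the isopropenyl dienone or to 1,2-addition at C7, or facial control at C5 may be poor. The fallback sets out from 9. Corey–Chaykovsky methylenation of the C5=C6 enone bond with dimethylsulfoxonium methylide (Me3S(O)I, NaH, DMSO, rt), on the face anti to the C10 side chain, should give the cyclopropyl ketone F1. Reductive cleavage of its C6–CH2 bond, the cyclopropane bond that overlaps with the carbonyl π system, with Li (2 equiv) in NH3/THF at −78 °C, followed by protonation of the enolate, turns the bridging methylene into CH3-19 and comes back to the route at 10.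

Step 4. The tetrasubstituted enone may not react, or methyl may be delivered anti to the neighbouring C10 substituent (syn to the isopropenyl group) instead of trans to the isopropenyl group. The fallback sets out from 3 and exchanges the roles of the two nucleophiles so that this opposite facial bias becomes productive. MeLi/CeCl3 (THF, −78 °C) gives the tertiary allylic alcohol F2, and pyridinium chlorochromate in CH2Cl2 transposes it to the enone F3, which carries CH3-20 on C9. But-3-enylmagnesium bromide with CuBr·SMe2 and Me3SiCl (THF, −78 → −20 °C) then adds the side chain from the up face, anti to the C10 substituent, to give silyl enol ether 6. Prolonged K2CO3/MeOH cleaves 6 and equilibrates C8 to the all-equatorial epimer, which rejoins the route at 7.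

Step 7. Thermodynamic control may be incomplete, giving the axial alcohol, or C8 may epimerise by enolisation in the basic medium. The fallback sets out from 10. LiBH(s-Bu)3 (THF, −78 °C) attacks from the up face, because the down face is shielded by the syn-axial CH3-20 and isopropenyl groups, and should give the axial alcohol F4. Mitsunobu inversion with acetic acid (PPh3, diisopropyl azodicarboxylate, toluene, 0 °C → rt) installs the equatorial acetate directly and comes back to the route at 12.

Further compounds
F1 | step 6 | cyclopropyl ketone: C5–C6 methano-bridged C7 ketone with the CH2 bridge up and the isopropenyl group down on C5 | CC(C)(C)[Si](C)(C)OC[C@@H]1[C@@](C)(CCC=C)[C@H](C)C(=O)[C@H]2C[C@@]12C(C)=C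
F2 | step 4 | tertiary allylic alcohol from 3 with methyl on C9 (both C9 epimers) | CC(C)(C)[Si](C)(C)OC[C@@H]1C(C)(O)C(C)=CC[C@H]1C(C)=C
F3 | step 4 | 2,3-dimethyl-5-isopropenyl-4-[(tert-butyldimethylsilyloxy)methyl]cyclohex-2-en-1-one, 4,5-trans | CC(C)(C)[Si](C)(C)OC[C@@H]1C(C)=C(C)C(=O)C[C@H]1C(C)=C
F4 | step 7 | C7 epimer of 11 (hydroxyl down, axial) | CC(C)(C)[Si](C)(C)OC[C@@H]1[C@@](C)(CCC=C)[C@H](C)[C@H](O)C[C@@]1(C(C)=C)C
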